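(The data come from a simulation with constants of no real substance; scatter was added.)

the same everywhere: catalyst 73 µM

| run | starting material | reagent | second substrate | temperature | remark | time |
|---|---|---|---|---|---|---|
| grey | 0.068 M | 0.084 M | 0.056 M | 55 °C | run made earlier |  |
| green | 0.076 M | 0.084 M | 0.056 M | 66 °C | run made earlier |  |
| amber | 0.091 M | 0.084 M | 0.056 M | 55 °C | run made earlier |  |
| teal | 0.056 M | 0.14 M | 0.056 M | 66 °C | run made earlier |  |
| noon | 0.12 M | 0.300 M | 0.0560 M | 70 °C |  | 5.0 h |
| spring | 0.056 M | 0.0840 M | 0.0560 M | 50 °C |  | 5.0 h |

grey run (percent of the starting material charged)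

| time / h | target / % |
|---|---|
| 0.200 | 3.4 |
| 0.417 | 5.5 |
| 0.667 | 7.0 |
| 1.33 | 13.7 |
| 2.50 | 19.0 |

green run (percent of the starting material charged)

| time / min | target / % |
|---|---|
| 5.00 | 3.1 |
| 20.0 | 6.2 |
| 40.0 | 9.4 |
| 50.0 | 11.2 |
| 60.0 | 12.4 |

amber run (percent of the starting material charged)

| time / h | target / % |
|---|---|
| 0.500 | 5.6 |
| 1.00 | 11.4 |
| 1.50 | 13.3 |
| 2.00 | 16.1 |
| 2.50 | 18.4 |

teal run (percent of the starting material charged)

| time / min | target / % |
|---|---|
| 15.0 | 7.6 |
| 25.0 | 11.5 |
| 40.0 | 16.2 |
| 50.0 | 18.3 |
| 60.0 | 20.7 |

(scatter of a reading: 0.5 percentage points)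

- what was read earlier has a scatter of 0.5 percentage points, one standard deviation

- which one finishes higher in amount of target, in percent of the starting material charged ("neither" within 2 percentage points) (noon / spring / neither)
- amount of target at the end, in percent of the starting material charged, noon
- amount of target at the end, in percent of the starting material charged, spring

The easy step is to turn each reading into the logarithm of the starting material left, counted as charge minus target. Read so, the green, amber and teal runs show an early bend and a straighter stretch after it, and the bend is behind 20.0 min into the green run and 1.00 h into the amber run. Two times matter: that bend time and the late half-life, the time in which the starting material halves on the straight stretch (a pseudo-first-order half-life). The stretches give 12.6 h in the amber run at 55 °C, and 6.76 h in the green run and 3.68 h in the teal run at 66 °C. Green over teal is 1.84 for a reagent ratio of 1.67, so I take the half-life as inverse in reagent.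

Because the amber half-life is much longer than its bend time, the slope after the bend is what to watch. With a factor of 2.06 from 55 °C to 66 °C, I reckon the late half-life at 1.32 h for noon and 17.5 h for spring. That gives 92.7 % target in noon and 17.9 % in spring, before the bend's head start is counted.

The forecast differs from my noon figure: “This suggests catalyst death”, it says, and it gives noon, with 43 % for noon and 24 % for spring.

The flask gives noon, with 84.4 % for noon and 26.1 % for spring.

    starting material + reagent + catalyst → catalyst + target (k = 6.90 M⁻² s⁻¹, Ea = 39.0 kJ mol⁻¹)
    second substrate + reagent + catalyst → catalyst + second product (k = 10.0 M⁻² s⁻¹, Ea = 37.0 kJ mol⁻¹)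
    reagent ⇌ dormant form (K = 1.10, k = 2.20 × 10⁻⁴ s⁻¹, Ea = 99.0 kJ mol⁻¹, ΔH = 3.00 kJ mol⁻¹)
    (constants at 50 °C)

In noon the reagent stood at 26.8 % of its charge at 2.50 h with 0.0962 M of dormant form beside it, and the catalyst stood at 100 % at 5.00 h. Between 2.50 h and 5.00 h the starting material in noon fell from 33.5 % to 15.6 %, a late half-life of 2.26 h against my 1.32 h.

For the neighbour of spring charged with 0.21 M of reagent, the ratio of charges turns 17.5 h into 7.01 h. It also turns the 11.5 h that spring's result amounts to over its whole run, bend included, into 4.59 h, which gives 53.0 % target; the flask gives 55.0 %.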